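**Strategy.** C7 is stereogenic only because the pyran carbon C1 is bonded to C8a and not to C5: without C1 the carbocycle (C4a, C5, C6, C7, C8, C8a) is a tautomerising, Cs-symmetric 2-acyloxy-2-methyl-1,3-dione. The route therefore oxidises first, without any stereocontrol, and desymmetrises second. The precursor of the key step is the achiral alkynyl quinol decanoate 8. A chiral isothiourea relays a formyl group from the enol oxygen to one of the two enantiotopic ring carbons (C8a); this forms C1–C8a, fixes the C7 configuration, and copper-mediated O2–C3 closure in the same flask completes the pyran ring. The ester is already in place.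

Key step: step 5

Remark 1: atom labels (C1, O2, C3 … C8a) are those of the isochromene core of the target and are used for the corresponding atoms of all precursors.
Remark 2: 8 is drawn as one enol tautomer; it is assumed that proton transfer between O6 and O8 interconverts its mirror-image tautomers quickly, so 8 is treated as achiral.
Remark 3: the sense of induction of the isothiourea in step 5 cannot be assigned in advance; the HyperBTM enantiomer that gives the 7R product is to be used, as indicated by the first run.

Step 1
Reactants: 1 2,6-dimethoxytoluene
Product: 3 5-bromo-1,3-dimethoxy-2-methylbenzene, via aryl pinacol boronate 2 (not isolated)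
Conditions: B2pin2 (1.0 equiv), [Ir(OMe)(cod)]2 (1.5 mol %), dtbpy (3 mol %), THF, 80 °C; evaporate; CuBr2 (3 equiv), MeOH/H2O 1:1, 80 °C
Reagents that add atoms: copper(II) bromide, [Cu+2].[Br-].[Br-] (bromine of 3); bis(pinacolato)diboron, CC1(C)OB(OC1(C)C)B1OC(C)(C)C(C)(C)O1 (boryl group of 2 only)
Why: Sterically controlled iridium-catalysed C–H borylation should functionalise only the ring position of 1 that has no ortho substituent (para to the methyl group), and copper(II)-mediated bromodeboronation of 2 should then give 3 in the same flask.

Step 2
Reactants: 3 5-bromo-1,3-dimethoxy-2-methylbenzene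
Product: 4 5-bromo-2-methylbenzene-1,3-diol
Conditions: BBr3 (2.5 equiv), CH2Cl2, −78 °C to rt; H2O
Reagents that add atoms: none
Why: Boron tribromide cleavage of aryl methyl ethers (Lewis adduct, then SN2 attack of bromide at methyl) should unmask both phenols while the aryl bromide stays inert.

Step 3
Reactants: 4 5-bromo-2-methylbenzene-1,3-diol; 5 non-1-yne
Product: 6 2-methyl-5-(non-1-yn-1-yl)benzene-1,3-diol
Conditions: PdCl2(PPh3)2 (3 mol %), CuI (5 mol %), Et3N (4 equiv), DMF, 70 °C, degassed
Reagents that add atoms: none
Why: Sonogashira coupling should form the C4a–C4 bond; the bromide is meta to both free hydroxyls, so the phenols are tolerated and no oxygen can cyclise onto the alkyne.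

Step 4
Reactants: 6 2-methyl-5-(non-1-yn-1-yl)benzene-1,3-diol; 7 decanoic acid
Product: 8 2-hydroxy-1-methyl-4-(non-1-yn-1-yl)-6-oxocyclohexa-2,4-dien-1-yl decanoate
Conditions: Pb(OAc)4 (1.05 equiv) pre-exchanged with 7 (6 equiv; toluene, AcOH removed in vacuo), added slowly to 6 in CH2Cl2, −20 °C
Reagents that add atoms: none
Why: Wessely-type acyloxylation: the aryloxy–lead(IV) carboxylate formed at either hydroxyl should deliver a decanoate ligand to the methyl-bearing carbon that is ortho to both oxygens (C7), giving a quinol ester that cannot rearomatise and in which no configuration is fixed, because its mirror-image enol tautomers interconvert.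

Step 5
Reactants: 8 2-hydroxy-1-methyl-4-(non-1-yn-1-yl)-6-oxocyclohexa-2,4-dien-1-yl decanoate; 9 1H-benzotriazole-1-carbaldehyde
Product: 12 (7R)-3-heptyl-7-methyl-6,8-dioxo-7,8-dihydro-6H-isochromen-7-yl decanoate, via enol formate 10 (not isolated), via C8a-formyl quinol ester 11 (not isolated)
Conditions: 9 (1.1 equiv), HyperBTM (10 mol %, a single enantiomer, chosen to give (7R)-12), iPr2NEt (1.2 equiv), CH2Cl2, −40 °C; then CuI (10 mol %), pH 7.2 phosphate buffer/MeCN, rt
Reagents that add atoms: none
Why: Proposed new method: the enolate of 8 is O-formylated by 9 to racemic enol formate 10, the isothiourea takes the formyl group off again to give a chiral N-formyl isothiouronium paired with the Cs-symmetric dienolate, and C–C bond formation at one of the two enantiotopic ring carbons (C8a, not C5) followed by enolisation gives the hydrogen-bonded β-hydroxy enal 11, so both enantiomers of 10 are funnelled through one achiral anion (stereoconvergent). The closest known reaction type is the Steglich-type O-to-C acyl transfer with chiral isothiourea or 4-aminopyridine catalysts, together with the achiral enol ester to 2-acyl-1,3-dione rearrangement; new here are the formyl group and the use of the transfer to choose between two enantiotopic carbons of a quinol dienolate and not between two faces. C7 itself is not touched: its configuration is defined by which flanking carbon receives C1, and that choice is made by the catalyst-bound formyl cation, which should approach the dienolate face anti to the bulky C7 decanoyloxy group and then distinguish C8a from C5 on that face, with the catalyst enantiomer matched to the (R) product. The step needs C- over O-formylation, secured by reversible O-formylation against irreversible formation of chelated 11, and C8a over C5, secured by the catalyst; the alkynyl arm carries no acidic C–H, so no third nucleophilic carbon competes. The pyran ring then closes by copper(I)-promoted 6-endo-dig attack of the formyl oxygen (O2) on alkyne carbon C3, and the incipient 2-benzopyrylium is quenched by loss of the C6–OH proton to give the neutral pyranoquinone 12, a closure mode known for o-alkynyl formyl quinols.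

**Compound list**

1 | 2,6-dimethoxytoluene | COc1cccc(OC)c1C | starting material
2 | 2-(3,5-dimethoxy-4-methylphenyl)-4,4,5,5-tetramethyl-1,3,2-dioxaborolane (formed in the flask) | COc1cc(B2OC(C)(C)C(C)(C)O2)cc(OC)c1C | intermediate
3 | 5-bromo-1,3-dimethoxy-2-methylbenzene | COc1cc(Br)cc(OC)c1C | intermediate
4 | 5-bromo-2-methylbenzene-1,3-diol | Cc1c(O)cc(Br)cc1O | intermediate
5 | non-1-yne | C#CCCCCCCC | starting material
6 | 2-methyl-5-(non-1-yn-1-yl)benzene-1,3-diol | CCCCCCCC#Cc1cc(O)c(C)c(O)c1 | intermediate
7 | decanoic acid | CCCCCCCCCC(=O)O | starting material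
8 | 2-hydroxy-1-methyl-4-(non-1-yn-1-yl)-6-oxocyclohexa-2,4-dien-1-yl decanoate (achiral through tautomerism, one tautomer drawn) | CCCCCCCCCC(=O)OC1(C)C(=O)C=C(C#CCCCCCCC)C=C1O | intermediate
9 | 1H-benzotriazole-1-carbaldehyde (N-formylbenzotriazole) | O=Cn1nnc2ccccc12 | starting material
10 | 2-(formyloxy)-1-methyl-4-(non-1-yn-1-yl)-6-oxocyclohexa-2,4-dien-1-yl decanoate (racemic, formed in the flask) | CCCCCCCCCC(=O)OC1(C)C(=O)C=C(C#CCCCCCCC)C=C1OC=O | intermediate
11 | (1R)-5-formyl-2-hydroxy-1-methyl-4-(non-1-yn-1-yl)-6-oxocyclohexa-2,4-dien-1-yl decanoate (formed in the flask) | CCCCCCCCCC(=O)O[C@]1(C)C(O)=CC(C#CCCCCCCC)=C(C=O)C1=O | intermediate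
12 | (7R)-3-heptyl-7-methyl-6,8-dioxo-7,8-dihydro-6H-isochromen-7-yl decanoate | CCCCCCCCCC(=O)O[C@]1(C)C(=O)C=C2C=C(CCCCCCC)OC=C2C1=O | target

**Totals.** Total step count: 5. Longest linear sequence: 5 steps (1 → 3 → 4 → 6 → 8 → 12).

**Steps most likely to fail**

Step 5 (key step, proposed new method). The formyl group may stay on oxygen or be lost by hydrolysis. C-formylation may occur outside the catalyst ion pair, or with poor discrimination between C8a and C5, so that enantioselectivity is low. The decanoyl group may also migrate from O7 to an enolate oxygen under the basic conditions. The fallback uses known chemistry and replaces site selection on the quinol by facial selection on the arene. It sets out from 6: Vilsmeier–Haack formylation (POCl3, DMF, 0 °C to rt, then aqueous NaOAc) at the position ortho to the alkyne should give 2,4-dihydroxy-3-methyl-6-(non-1-yn-1-yl)benzaldehyde F1. Copper(I)/sparteine/O2 hydroxylative dearomatisation ([Cu(MeCN)4]PF6, iPr2NEt, DMAP, O2, CH2Cl2, −10 °C, with (−)-sparteine or the (+)-sparteine surrogate, whichever leads to the 7R series), followed by buffered copper-catalysed cycloisomerisation, should give (7R)-3-heptyl-7-hydroxy-7-methyl-6H-isochromene-6,8(7H)-dione F2. Esterification of the tertiary alcohol (decanoyl chloride, Et3N, DMAP, CH2Cl2) rejoins the route at 12.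

Step 4. Ligand transfer may go to the unsubstituted ring carbons (leading back to aromatic catechol-type esters), the nucleophilic product may be oxidised a second time, or residual acetate may be transferred in place of decanoate. The fallback separates oxygenation from esterification. It sets out from 6: ortho-hydroxylation with stabilised IBX (SIBX, THF, rt) at the methyl-bearing carbon should give 5,6-dihydroxy-6-methyl-3-(non-1-yn-1-yl)cyclohexa-2,4-dien-1-one F3. Decanoyl chloride and Et3N (CH2Cl2, −78 °C) should acylate the acidic enol oxygen to give the vinylogous anhydride 6-hydroxy-6-methyl-3-(non-1-yn-1-yl)-5-oxocyclohexa-1,3-dien-1-yl decanoate F4. Catalytic DMAP at rt should then drive the 1,2 O-to-O acyl shift to the neighbouring tertiary oxygen, which rejoins the route at 8.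

Step 3. Oxidative addition into the phenoxide-bearing, electron-rich bromide may be slow, and oxidative homocoupling of the alkyne may dominate. The fallback couples before the phenols are unmasked. It sets out from 3: copper-free Sonogashira coupling with 5 (PdCl2(MeCN)2, XPhos, Cs2CO3, MeCN, 80 °C) should give 1,3-dimethoxy-2-methyl-5-(non-1-yn-1-yl)benzene F5. Demethylation at low temperature (BBr3, CH2Cl2, −78 to 0 °C, short contact to avoid bromoboration of the alkyne) rejoins the route at 6.

**Further compounds**

F1 | step 5 | 2,4-dihydroxy-3-methyl-6-(non-1-yn-1-yl)benzaldehyde | CCCCCCCC#Cc1cc(O)c(C)c(O)c1C=O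
F2 | step 5 | (7R)-3-heptyl-7-hydroxy-7-methyl-6H-isochromene-6,8(7H)-dione | O[C@]1(C)C(=O)C=C2C=C(CCCCCCC)OC=C2C1=O
F3 | step 4 | 5,6-dihydroxy-6-methyl-3-(non-1-yn-1-yl)cyclohexa-2,4-dien-1-one | CCCCCCCC#CC1=CC(=O)C(C)(O)C(O)=C1
F4 | step 4 | 6-hydroxy-6-methyl-3-(non-1-yn-1-yl)-5-oxocyclohexa-1,3-dien-1-yl decanoate (racemic) | CCCCCCCCCC(=O)OC1=CC(C#CCCCCCCC)=CC(=O)C1(C)O
F5 | step 3 | 1,3-dimethoxy-2-methyl-5-(non-1-yn-1-yl)benzene | CCCCCCCC#Cc1cc(OC)c(C)c(OC)c1
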